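**Plan**

- Retrosynthesis: kumbicin C (12) is traced back to a MOM ether carrying two C2'-silyl groups. Both pyrrole rings are then opened at N1'–C2' and C3'–C3a'. This is possible because each indole is attached through C3' to the benzene ring of the chromene (at C5 and at C8) and bears only hydrogen at C2', so each maps onto an aryl silylalkyne plus 2-iodoaniline.
- Further cuts: the two C5/C8–alkyne bonds (Sonogashira), the two C–Br bonds, and the C4–C4a and O1–C2 bonds of the pyran ring (acylative annulation of 2-methoxyhydroquinone with 3-methylbut-2-enoic acid).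
- Forward order: the pyranone ring is built first. C5 and C8 are brominated while C3–C4 is still a saturated ketone, because an electron-rich chromene double bond would not be expected to survive NBS. Then follow ketone to alkene, MOM protection, two alkynes, both pyrrole rings in one palladium-catalysed operation, and global deprotection.
- Stereochemistry: the target has no stereocentre. The only one on the route (C4 of alcohol 5) is formed racemic and removed in the same step.

Key step: step 6

Assumption: rotation about the two aryl–indole bonds of the target is taken as free on the laboratory time scale, so no axial stereochemistry has to be set.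

**Route**

Step 1
Reactants: 1 2-methoxyhydroquinone; 2 3-methylbut-2-enoic acid
Product: 3 6-hydroxy-7-methoxy-2,2-dimethylchroman-4-one
Conditions: P2O5/MeSO3H (Eaton's reagent), 70 °C
Reagents that add atoms: none
Why: Friedel–Crafts acylation at the ring carbon para to the methoxy group, followed by oxa-Michael closure of the neighbouring hydroxyl onto the enone (the usual one-pot chroman-4-one annulation of phenols with 3,3-dimethylacrylic acid), should build the pyranone ring with the 6-hydroxy-7-methoxy pattern, since that carbon is the only unhindered site activated by both an ortho hydroxyl and a para methoxy group.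

Step 2
Reactants: 3 6-hydroxy-7-methoxy-2,2-dimethylchroman-4-one
Product: 4 5,8-dibromo-6-hydroxy-7-methoxy-2,2-dimethylchroman-4-one
Conditions: NBS (2.1 equiv), DMF, 0 °C to rt
Reagents that add atoms: N-bromosuccinimide, O=C1CCC(=O)N1Br
Why: Electrophilic aromatic bromination should fill the only two free ring positions, C5 ortho to the phenol and C8 between the two ether oxygens, and it is placed here because the C3–C4 unit is still a saturated ketone that NBS leaves alone, while the carbonyl tempers oxidation of the electron-rich phenol.

Step 3
Reactants: 4 5,8-dibromo-6-hydroxy-7-methoxy-2,2-dimethylchroman-4-one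
Product: 6 5,8-dibromo-7-methoxy-2,2-dimethyl-2H-chromen-6-ol, via racemic chromane-4,6-diol 5 (not isolated)
Conditions: NaBH4, MeOH/THF, 0 °C to rt; aq. NH4Cl work-up; then crude 5, p-TsOH·H2O (cat.), toluene, 80 °C
Reagents that add atoms: none
Why: Borohydride reduction of the aryl ketone gives benzylic alcohol 5, whose acid-catalysed E1 dehydration through the C4 cation (stabilised by the para C7 methoxy group) can only eliminate toward C3 and should give the 2H-chromene; running it on the free phenol keeps the acid away from the later acetal, and the stereocentre of 5 disappears again.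

Step 4
Reactants: 6 5,8-dibromo-7-methoxy-2,2-dimethyl-2H-chromen-6-ol
Product: 7 5,8-dibromo-7-methoxy-6-(methoxymethoxy)-2,2-dimethyl-2H-chromene
Conditions: MOMCl, i-Pr2NEt, CH2Cl2, 0 °C to rt
Reagents that add atoms: chloromethyl methyl ether, COCCl
Why: O-alkylation of the phenol with MOMCl (Williamson-type acetal formation) should mask the C6 oxygen with a group small enough for the doubly flanked position and inert to amine, carbonate and palladium in steps 5 and 6.

Step 5
Reactants: 7 5,8-dibromo-7-methoxy-6-(methoxymethoxy)-2,2-dimethyl-2H-chromene; 8 trimethylsilylacetylene (3 equiv)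
Product: 9 7-methoxy-6-(methoxymethoxy)-2,2-dimethyl-5,8-bis[(trimethylsilyl)ethynyl]-2H-chromene
Conditions: PdCl2(PhCN)2 (6 mol%), [(t-Bu)3PH]BF4 (12 mol%), CuI (4 mol%), i-Pr2NH, 1,4-dioxane, 60 °C, sealed tube
Reagents that add atoms: none
Why: Double Sonogashira coupling, in which the bulky, electron-rich P(t-Bu)3 ligand promotes oxidative addition into electron-rich, di-ortho-substituted aryl bromides and the slim alkyne is the smallest carbon nucleophile that can be brought to C5 and C8.

Step 6
Reactants: 9 7-methoxy-6-(methoxymethoxy)-2,2-dimethyl-5,8-bis[(trimethylsilyl)ethynyl]-2H-chromene; 10 2-iodoaniline (3 equiv)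
Product: 11 7-methoxy-6-(methoxymethoxy)-2,2-dimethyl-5,8-bis[2-(trimethylsilyl)-1H-indol-3-yl]-2H-chromene
Conditions: Pd(OAc)2 (10 mol%), LiCl (2 equiv), Na2CO3 (5 equiv), DMF, 100 °C, argon
Reagents that add atoms: none
Why: Pd(OAc)2 is reduced in situ to zerovalent palladium, which inserts into the C–I bond of 10; the chloride-ligated arylpalladium species then adds syn across a silylalkyne of 9, the aryl group going to the chromenyl-bearing carbon and palladium to the silyl-bearing carbon. Coordination of the amino group, deprotonation by carbonate and C–N reductive elimination from the six-membered azapalladacycle close the pyrrole ring, and the same cycle at the second alkyne closes the other, so both rings arise by carbopalladation followed by ring-closing C–N reductive elimination. The closest known reaction is the Larock indole synthesis of 2-iodoaniline with 1-aryl-2-silylalkynes, which gives 3-aryl-2-silylindoles. No stereocentre is formed; hindered rotation about the two aryl–indole axes may show up as rotamers of 11, which is of no consequence because the silyl groups leave in step 7. The step needs insertion regioselectivity (silicon at C2', chromenyl at C3'), secured by the bulky trimethylsilyl group taking the palladium-bound carbon, and it needs the C6 oxygen to stay out of the reaction, secured by the MOM ether, which excludes oxypalladation to a benzofuran; Na2CO3 is chosen as the mildest workable base to limit loss of silicon from the alkynes. Because syn addition places palladium trans to the chromenyl group, the vinylpalladium intermediate cannot reach the C3=C4 double bond, so no Heck-type path should compete.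

Step 7
Reactants: 11 7-methoxy-6-(methoxymethoxy)-2,2-dimethyl-5,8-bis[2-(trimethylsilyl)-1H-indol-3-yl]-2H-chromene
Product: 12 kumbicin C, 5,8-di(1H-indol-3-yl)-7-methoxy-2,2-dimethyl-2H-chromen-6-ol
Conditions: HCl (1.25 M in MeOH), THF, rt to 40 °C, argon
Reagents that add atoms: none
Why: Acid-mediated ipso-protodesilylation at C2' of both 2-silylindoles and acid-catalysed methanolysis of the MOM acetal should proceed together in methanolic HCl, the usual conditions for each cleavage, leaving the free phenol and two 2-unsubstituted indoles.

**Compound list**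

1 | 2-methoxyhydroquinone (2-methoxybenzene-1,4-diol) | COc1cc(O)ccc1O | starting material
2 | 3-methylbut-2-enoic acid | CC(C)=CC(=O)O | starting material
3 | 6-hydroxy-7-methoxy-2,2-dimethylchroman-4-one | COc1cc2c(cc1O)C(=O)CC(C)(C)O2 | intermediate
4 | 5,8-dibromo-6-hydroxy-7-methoxy-2,2-dimethylchroman-4-one | COc1c(O)c(Br)c2c(c1Br)OC(C)(C)CC2=O | intermediate
5 | 5,8-dibromo-7-methoxy-2,2-dimethylchromane-4,6-diol (racemic at C4) | COc1c(O)c(Br)c2c(c1Br)OC(C)(C)CC2O | intermediate (not isolated)
6 | 5,8-dibromo-7-methoxy-2,2-dimethyl-2H-chromen-6-ol | COc1c(O)c(Br)c2c(c1Br)OC(C)(C)C=C2 | intermediate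
7 | 5,8-dibromo-7-methoxy-6-(methoxymethoxy)-2,2-dimethyl-2H-chromene | COc1c(OCOC)c(Br)c2c(c1Br)OC(C)(C)C=C2 | intermediate
8 | trimethylsilylacetylene | C#C[Si](C)(C)C | starting material
9 | 7-methoxy-6-(methoxymethoxy)-2,2-dimethyl-5,8-bis[(trimethylsilyl)ethynyl]-2H-chromene | COc1c(OCOC)c(C#C[Si](C)(C)C)c2c(c1C#C[Si](C)(C)C)OC(C)(C)C=C2 | intermediate
10 | 2-iodoaniline | Nc1ccccc1I | starting material
11 | 7-methoxy-6-(methoxymethoxy)-2,2-dimethyl-5,8-bis[2-(trimethylsilyl)-1H-indol-3-yl]-2H-chromene | COc1c(OCOC)c(-c2c([Si](C)(C)C)[nH]c3ccccc23)c2c(c1-c1c([Si](C)(C)C)[nH]c3ccccc13)OC(C)(C)C=C2 | intermediate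
12 | kumbicin C, 5,8-di(1H-indol-3-yl)-7-methoxy-2,2-dimethyl-2H-chromen-6-ol | COc1c(O)c(-c2c[nH]c3ccccc23)c2c(c1-c1c[nH]c3ccccc13)OC(C)(C)C=C2 | target

**Count**

Total steps: 7. Longest linear sequence: 7 steps (1 to 12); compounds 2, 8 and 10 are bought and enter directly.

**Steps most likely to fail**

Step 6. Both alkynes sit between two ortho substituents, so the second annulation may be slow. During the long heating the base may strip silicon from the alkynes, and the resulting terminal alkynes would oligomerise on palladium. The very hindered aryl group may also erode the insertion regiochemistry. The fallback gives up the annulation and attaches the finished indoles; it sets out from 7 and comes back at 12. Double Suzuki–Miyaura coupling of 7 with tert-butyl 3-(4,4,5,5-tetramethyl-1,3,2-dioxaborolan-2-yl)-1H-indole-1-carboxylate (Pd(OAc)2, SPhos, K3PO4, toluene/H2O, 90 °C) should give di-tert-butyl 3,3'-[7-methoxy-6-(methoxymethoxy)-2,2-dimethyl-2H-chromene-5,8-diyl]bis(1H-indole-1-carboxylate) F1. Catalytic NaOMe in MeOH/THF at rt should remove both carbamates to give 7-methoxy-6-(methoxymethoxy)-2,2-dimethyl-5,8-di(1H-indol-3-yl)-2H-chromene F2. Methanolic HCl as in step 7 should then cleave the acetal to give 12.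

Step 5. Oxidative addition into two electron-rich, di-ortho-substituted C–Br bonds may be slow enough that copper-mediated oxidative homocoupling consumes the alkyne and the reaction stalls after the first coupling. The fallback replaces the copper acetylide by a preformed organozinc nucleophile (Negishi alkynylation); it sets out from 7 and comes back at 9. Compound 8 is deprotonated with n-BuLi (THF, −78 °C) and transmetalated with ZnCl2 to chloro[(trimethylsilyl)ethynyl]zinc F3. This is coupled with 7 using Pd[P(t-Bu)3]2 in THF at 60 °C, conditions under which no alkyne homocoupling can occur and transmetalation at hindered palladium centres is known to be efficient.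

Step 7. In the time the hindered acetal needs to cleave, acid may add methanol or an indole C2' position across the electron-rich C3=C4 bond, or start oligomerisation of the chromene. The fallback removes acid from the endgame by changing the phenol protecting group to one that leaves with fluoride; it sets out from 6 and comes back at 12. Phenol 6 is alkylated with SEMCl and i-Pr2NEt in CH2Cl2 to give 5,8-dibromo-7-methoxy-2,2-dimethyl-6-{[2-(trimethylsilyl)ethoxy]methoxy}-2H-chromene F4. Sonogashira coupling with 8 under the conditions of step 5 should give 7-methoxy-2,2-dimethyl-6-{[2-(trimethylsilyl)ethoxy]methoxy}-5,8-bis[(trimethylsilyl)ethynyl]-2H-chromene F5. Annulation with 10 under the conditions of step 6 should give 7-methoxy-2,2-dimethyl-6-{[2-(trimethylsilyl)ethoxy]methoxy}-5,8-bis[2-(trimethylsilyl)-1H-indol-3-yl]-2H-chromene F6. Excess Bu4NF in THF/DMPU at 70 °C should then cleave the acetal and both C2'–Si bonds in one basic operation to give 12.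

**Further compounds**

F1 | step 6 | di-tert-butyl 3,3'-[7-methoxy-6-(methoxymethoxy)-2,2-dimethyl-2H-chromene-5,8-diyl]bis(1H-indole-1-carboxylate) | COc1c(OCOC)c(-c2cn(C(=O)OC(C)(C)C)c3ccccc23)c2c(c1-c1cn(C(=O)OC(C)(C)C)c3ccccc13)OC(C)(C)C=C2
F2 | step 6 | 7-methoxy-6-(methoxymethoxy)-2,2-dimethyl-5,8-di(1H-indol-3-yl)-2H-chromene | COc1c(OCOC)c(-c2c[nH]c3ccccc23)c2c(c1-c1c[nH]c3ccccc13)OC(C)(C)C=C2
F3 | step 5 | chloro[(trimethylsilyl)ethynyl]zinc | C[Si](C)(C)C#C[Zn]Cl
F4 | step 7 | 5,8-dibromo-7-methoxy-2,2-dimethyl-6-{[2-(trimethylsilyl)ethoxy]methoxy}-2H-chromene | COc1c(OCOCC[Si](C)(C)C)c(Br)c2c(c1Br)OC(C)(C)C=C2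
F5 | step 7 | 7-methoxy-2,2-dimethyl-6-{[2-(trimethylsilyl)ethoxy]methoxy}-5,8-bis[(trimethylsilyl)ethynyl]-2H-chromene | COc1c(OCOCC[Si](C)(C)C)c(C#C[Si](C)(C)C)c2c(c1C#C[Si](C)(C)C)OC(C)(C)C=C2
F6 | step 7 | 7-methoxy-2,2-dimethyl-6-{[2-(trimethylsilyl)ethoxy]methoxy}-5,8-bis[2-(trimethylsilyl)-1H-indol-3-yl]-2H-chromene | COc1c(OCOCC[Si](C)(C)C)c(-c2c([Si](C)(C)C)[nH]c3ccccc23)c2c(c1-c1c([Si](C)(C)C)[nH]c3ccccc13)OC(C)(C)C=C2
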